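## Structural features

The target is an 8-O-4′ neolignan acid made of two benzene rings and an open three-carbon chain: ring A is a 4-hydroxy-3-methoxyphenyl ring and ring B is a 3,5-dimethoxybenzoic acid whose C4′ oxygen is the ether link; there is no other ring. The chain C7–C8–C9 joins them: C7 is a benzylic secondary carbinol bonded to C1 of ring A, C8 carries the ether oxygen O4′ to ring B, and C9 is a primary CH2OH group. C7 and C8 are neighbouring stereocentres, both S, which is the threo (syn) arrangement of the C7 hydroxyl and the C8 aryloxy group. The fragile parts are the 4-hydroxybenzylic alcohol at C7 (ionisation under acid with epimerisation or elimination, hydrogenolysis over noble metals, phenolate-driven loss of hydroxide in hot base), the oxidisable free phenol and, in carbonyl-containing intermediates, the acidic C8–H. The connectivity is simple; the real difficulty is to fix the relative and absolute configuration of two oxygen-bearing centres on a freely rotating chain while making an aryl alkyl ether at a phenol oxygen flanked by two methoxy groups. The key step uses exactly that crowded ether: O4′ on C8 is twisted out of the plane of ring B and sits beside the C3′/C5′ methoxy oxygens, so that, together with the C7 carbonyl oxygen of an aldehyde precursor, it can hold a magnesium centre and let the C8 centre decide on which face C1 of ring A is joined to C7.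

## Logic of the disconnections

12 from 11: the carboxyl group of ring B is traced back to its methyl ester (forward: cleavage of the acyl C–OCH3 bond by hydroxide). A free acid cannot pass through the hydride and organomagnesium steps, and the ester is already present in the commercial ring B unit. The gain is that all intermediates are neutral and easy to purify. The demand is hydrolysis at room temperature with the ring A phenol and the C7 carbinol unprotected, followed by an acidification no stronger than pH 3.

11 from 10: the O9–H and the ring A O4–H bonds are traced back to two O–Si bonds. Putting the same silyl group on both oxygens lets one fluoride treatment unmask both and avoids any hydrogenolysis next to the benzylic C7–O bond. The gain is one operation for two protecting groups. The demand is a buffered fluoride source so that the liberated phenoxide and the ester do not meet a strongly basic medium.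

10 from 6 and 9: the bond from C1 of ring A to C7 is cut. It is the only carbon–carbon bond beside C8, so its formation can be steered by the existing C8 centre and the oxygen donors of ring B. The gain is a convergent split into a ring A nucleophile and a ring B electrophile that already holds C7–C9, each a few steps from commercial material. The demand is that the alpha-chelated pathway wins, that 6 keeps its configuration until it reacts, and that the aldehyde reacts before the ring B ester.

9 from 8: the C–Mg bond is traced back to the C–Br bond. This is the simplest way to make C1 of ring A nucleophilic. The demand is that the aryl silyl ether survives magnesium insertion.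

8 from 7: the ring A O–Si bond is cut. The phenol must be masked for the organometallic step, and the silyl group is chosen to match the one on O9. 7 is commercial.

6 from 5: the C7–H bond of the aldehyde is traced back to the C7–OCH3 bond of an ester. The alpha-aryloxy aldehyde is too labile to carry through several steps, whereas the ester is a storable carrier of C7. The demand is a hydride transfer that stops at the aldehyde, distinguishes the activated aliphatic ester from the ring B benzoate, and leaves C8 untouched.

5 from 3 and 4: the C8–O4′ bond is cut. A hindered aryl ether is best made by SN2 displacement at a carbon activated by an adjacent carbonyl group, and the inversion turns the (R) centre of the chiral pool into the required (S) centre. The gain is separation of ring B (4, commercial) from a chiral three-carbon unit. The demand is clean inversion with a phenol flanked by two ortho substituents, without elimination.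

3 from 2: the O9–Si bond is cut. The demand is selective silylation of the primary hydroxyl in the presence of the secondary one.

2 from 1: the two acetal C–O bonds are cut, which leads back to a commercial chiral-pool ester. The demand is acetal cleavage without loss of the methyl ester.

## Other disconnections considered

Alternative 1: The cut removes the C8–O4′ and C7–C8 bonds together and leaves three commercial pieces: 4, ethyl diazoacetate A2 and vanillin acetate A3.
- Forward key step: Rh2(OAc)4 (divalent rhodium) would convert A2 into a carbenoid and the phenol oxygen of 4 would add to it. The resulting oxonium ylide would be trapped by A3, activated and oriented by a chiral BINOL-derived phosphoric acid, to give the threo hydroxy ester A1 with both stereocentres.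
- In its favour: two skeletal bonds and both stereocentres are made in one operation, O9 needs no protecting group, and no configurationally labile aldehyde appears. Only a borohydride reduction of the aliphatic ester and hydrolysis of the acetate and the benzoate would remain, so roughly three steps in all.
- Against it here: ylide trapping is best founded for aryl-substituted diazo esters. With the acceptor-only A2 and an acidic phenol, the 1,2-proton shift to a plain aryloxyacetate should be fast. A3 is an electron-rich and therefore weak electrophile. The threo/erythro and facial outcome would depend on a catalyst–substrate match for which a phenol flanked by two methoxy groups has no close analogy.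
- Comparison: on structure the two plans are equal, since both carry C9 as an ester that must be reduced beside the ring B benzoate. On mechanism the alternative relies on catalyst control of two new centres, whereas the chosen plan uses a chiral-pool centre of certain configuration to steer one new centre; the absolute configuration is therefore more secure in the chosen plan, while the relative configuration is uncertain in both. On step economy the alternative is clearly the better.

Alternative 2: The cut is the C8–O4′ bond, made late and with the C7 carbinol already present.
- Forward key step: Pd2(dba)3 (zerovalent palladium) with a diphosphine ligand would ionise the allylic C8–O bond of the trans epoxide A5 with inversion. 4 would then attack the π-allyl intermediate at C8 with a second inversion, guided by the C7 alkoxide, to give A4 with net retention.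
- In its favour: the threo relationship follows stereospecifically from the trans geometry of A5 and does not depend on a chelate, a point on which this plan is better than the chosen one. C8 is never next to a carbonyl group and cannot epimerise, also a better point. The conditions are neutral.
- Against it here: A5 is an aryl vinyl epoxide of an electron-rich arene, activated at both C–O bonds and liable to benzylic ionisation and rearrangement, and it would itself need an enantioselective synthesis of several steps. Attack of a bulky phenol at the internal carbon must win over attack at the allyl terminus. Afterwards the vinyl group has to be cut down to C9 by ozonolysis and reduction in the presence of two electron-rich rings, followed by ester hydrolysis and removal of the benzyl ether with H2 over Pd/C next to the C7 carbinol.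
- Comparison: on structure the chosen plan is leaner, because its three-carbon unit has the right number of carbons from the start, whereas A4 carries one carbon too many. On mechanism the double inversion is the more dependable source of relative configuration. On step economy the alternative is at best equal and probably longer.

Alternative 3: The cut is the C7–H bond; the racemic keto ester A7 is the precursor and both centres are set in one reduction.
- Forward key step: RuCl(p-cymene)[(R,R)-TsDPEN] (divalent ruthenium) with HCO2H/Et3N would transfer hydride to the C7 ketone of the enantiomer of A7 that fits the catalyst, while C8 equilibrates through the enol, to give the syn hydroxy ester A6.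
- In its favour: no chiral pool and no organometallic reagent are needed, and A7 should be reachable from 4 in about three steps. Syn-selective dynamic kinetic reduction of alpha-oxygenated beta-keto esters rests on firmer ground than magnesium chelation by an aryl ether, so in reliability of the relative configuration this alternative is judged the equal of the chosen plan and probably the better. The later conversion of the aliphatic ester into C9 is a full borohydride reduction, which is easier to control than a partial reduction to an aldehyde, also a better point.
- Against it here: 4-alkoxyaryl ketones are slow in transfer hydrogenation. The very large aryloxy group at C8 could change the rate of enolisation or the syn/anti preference. A6 could suffer retro-aldol cleavage or loss of aryloxide in the amine medium. The absolute configuration would rest on the sense of the catalyst and not on a stereocentre of known origin.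
- Comparison: on structure both plans pass through the same threo skeleton with C9 at the ester level at some stage. On mechanism catalyst control of both centres stands against substrate control of one. On step economy the alternative, at roughly seven to eight steps including hydrolysis and hydrogenolysis at the end, is equal to or slightly better than the nine steps proposed here.

Key step: step 7

Remark: all descriptors were derived by the CIP rules and are mutually consistent: the (R) centre of 1–3 becomes (S) in 5 and 6 through one inversion, and the (S) aldehyde 6 leads to the (1S,2S) = (7S,8S) threo series 10–12. 6 is assumed to hold its configuration between work-up and use at −78 °C.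

## Route

Step 1
Reactants: 1 methyl (4R)-2,2-dimethyl-1,3-dioxolane-4-carboxylate
Product: 2 methyl (2R)-2,3-dihydroxypropanoate
Conditions: sulfonic acid ion-exchange resin (H+ form), MeOH/H2O 9:1, 40 °C; filter, concentrate
Reagents that add atoms: none
Why: Acid-catalysed acetal hydrolysis frees the 1,2-diol; the methyl ester survives in the methanol-rich medium and the stereocentre is not involved, so it stays R.

Step 2
Reactants: 2 methyl (2R)-2,3-dihydroxypropanoate
Product: 3 methyl (2R)-2-hydroxy-3-[(triisopropylsilyl)oxy]propanoate
Conditions: i-Pr3SiCl (1.05 equiv), imidazole (2.2 equiv), DMF, 0 °C → rt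
Reagents that add atoms: chlorotriisopropylsilane, CC(C)[Si](Cl)(C(C)C)C(C)C
Why: Imidazole-mediated silyl ether formation; the bulky silyl chloride should select the primary hydroxyl over the secondary one, which is hindered and deactivated by the adjacent ester.

Step 3
Reactants: 3 methyl (2R)-2-hydroxy-3-[(triisopropylsilyl)oxy]propanoate; 4 methyl 4-hydroxy-3,5-dimethoxybenzoate (methyl syringate)
Product: 5 methyl 3,5-dimethoxy-4-{[(2S)-1-methoxy-1-oxo-3-[(triisopropylsilyl)oxy]propan-2-yl]oxy}benzoate
Conditions: PPh3 (1.3 equiv), DIAD (1.3 equiv), toluene, 0 °C → rt
Reagents that add atoms: none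
Why: Mitsunobu etherification: the secondary hydroxyl is activated on phosphorus and displaced by the phenoxide of 4, which is acidic enough because of its para ester, in an SN2 reaction accelerated by the adjacent carbonyl group. Inversion turns the (R) carbinol into the (S) aryl ether, which is the C8 configuration of the target.

Step 4
Reactants: 5 methyl 3,5-dimethoxy-4-{[(2S)-1-methoxy-1-oxo-3-[(triisopropylsilyl)oxy]propan-2-yl]oxy}benzoate
Product: 6 methyl 3,5-dimethoxy-4-{[(2S)-1-oxo-3-[(triisopropylsilyl)oxy]propan-2-yl]oxy}benzoate
Conditions: i-Bu2AlH (1.1 equiv), CH2Cl2, −78 °C; MeOH at −78 °C, then aq. potassium sodium tartrate; crude aldehyde used at once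
Reagents that add atoms: none
Why: Partial reduction of an ester by an aluminium hydride: the alpha-aryloxy aliphatic ester is more electrophilic than the conjugated, electron-rich ring B benzoate, and its tetrahedral aluminium adduct should persist at −78 °C and collapse to the aldehyde only on work-up. C8 is not touched, and immediate use of 6 limits epimerisation.

Step 5
Reactants: 7 4-bromo-2-methoxyphenol
Product: 8 (4-bromo-2-methoxyphenoxy)triisopropylsilane
Conditions: i-Pr3SiCl (1.1 equiv), imidazole (2.2 equiv), DMF, rt
Reagents that add atoms: chlorotriisopropylsilane, CC(C)[Si](Cl)(C(C)C)C(C)C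
Why: Standard silylation of a phenol; the aryl silyl ether is inert to magnesium and to arylmagnesium species and is removed later together with the silyl group on O9.

Step 6
Reactants: 8 (4-bromo-2-methoxyphenoxy)triisopropylsilane
Product: 9 {3-methoxy-4-[(triisopropylsilyl)oxy]phenyl}magnesium bromide (titrated solution)
Conditions: Mg turnings, I2 (cat.), Et2O, reflux
Reagents that add atoms: magnesium, [Mg]
Why: Grignard reagent formation by insertion of magnesium into the aryl C–Br bond; diethyl ether is used so that the reagent brings no strongly coordinating solvent into the chelation-controlled step.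

Step 7
Reactants: 6 methyl 3,5-dimethoxy-4-{[(2S)-1-oxo-3-[(triisopropylsilyl)oxy]propan-2-yl]oxy}benzoate; 9 {3-methoxy-4-[(triisopropylsilyl)oxy]phenyl}magnesium bromide
Product: 10 methyl 4-{[(1S,2S)-1-hydroxy-1-{3-methoxy-4-[(triisopropylsilyl)oxy]phenyl}-3-[(triisopropylsilyl)oxy]propan-2-yl]oxy}-3,5-dimethoxybenzoate
Conditions: MgBr2·OEt2 (3 equiv), CH2Cl2, −78 °C, 30 min; then 9 (1.5 equiv, ca. 0.5 M in Et2O) dropwise, −78 °C; sat. aq. NH4Cl
Reagents that add atoms: none
Why: MgBr2·OEt2 is expected to bind the aldehyde oxygen and the twisted ether oxygen on C8 in a five-membered chelate, with an ortho methoxy oxygen of ring B available as a third donor, and the aryl group of 9 is then transferred to the carbonyl carbon C7 (polar 1,2-addition that forms the C1(ring A)–C7 bond; no ring is closed). The closest known reaction type is the Cram-chelate addition of Grignard reagents to alpha-alkoxy aldehydes precomplexed with a magnesium halide in a weakly coordinating solvent. In the chelate the C7=O and C8–O bonds are held syn-periplanar, so the two faces of C7 are flanked by the C8 hydrogen and by the C9 silyloxymethyl arm; entry past the hydrogen turns the (S) aldehyde into the (7S) carbinol, the syn (threo) 1S,2S product, so the new centre is controlled only by the C8 centre inherited from 1. The selectivity needed is alpha-chelation over the dipolar Felkin–Anh pathway and over a six-membered chelate through O9, both of which would give the erythro epimer. It should be secured by the bulky, non-donating silyl group on O9, by the higher basicity of an aryl ether oxygen that cannot conjugate with its ring and has a methoxy donor beside it, by complexation before the nucleophile arrives, and by the absence of a strongly donating solvent. Aldehyde-over-ester chemoselectivity follows from the large rate difference at −78 °C; the excess MgBr2·OEt2 allows for binding to the ring B ester carbonyl. The aldehyde is used fresh and cold so that C8 is not epimerised before the bond is formed.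

Step 8
Reactants: 10 methyl 4-{[(1S,2S)-1-hydroxy-1-{3-methoxy-4-[(triisopropylsilyl)oxy]phenyl}-3-[(triisopropylsilyl)oxy]propan-2-yl]oxy}-3,5-dimethoxybenzoate
Product: 11 methyl 4-{[(1S,2S)-1,3-dihydroxy-1-(4-hydroxy-3-methoxyphenyl)propan-2-yl]oxy}-3,5-dimethoxybenzoate
Conditions: Bu4NF (3 equiv), AcOH (3 equiv), THF, 0 °C → rt
Reagents that add atoms: none
Why: Fluoride-induced cleavage of both Si–O bonds, driven by the strong Si–F bond; acetic acid buffers the medium so that the phenoxide and the methyl ester do not meet free alkoxide, and neither stereocentre takes part.

Step 9
Reactants: 11 methyl 4-{[(1S,2S)-1,3-dihydroxy-1-(4-hydroxy-3-methoxyphenyl)propan-2-yl]oxy}-3,5-dimethoxybenzoate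
Product: 12 4-{[(1S,2S)-1,3-dihydroxy-1-(4-hydroxy-3-methoxyphenyl)propan-2-yl]oxy}-3,5-dimethoxybenzoic acid
Conditions: LiOH·H2O (4 equiv), THF/H2O 3:1, rt, under Ar; then 1 M HCl to pH 3 at 0 °C, EtOAc extraction
Reagents that add atoms: lithium hydroxide, [Li+].[OH-]
Why: Ester saponification by acyl–oxygen cleavage; the unhindered ring B methyl ester should hydrolyse at room temperature, the ring A phenolate is expected to be stable under these conditions without air and heat, and brief cold acidification to pH 3 releases the acid without ionising the C7 carbinol, so both stereocentres are kept.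

## Compound list

1 | methyl (4R)-2,2-dimethyl-1,3-dioxolane-4-carboxylate | COC(=O)[C@H]1COC(C)(C)O1 | starting material
2 | methyl (2R)-2,3-dihydroxypropanoate | COC(=O)[C@H](O)CO | intermediate
3 | methyl (2R)-2-hydroxy-3-[(triisopropylsilyl)oxy]propanoate | COC(=O)[C@H](O)CO[Si](C(C)C)(C(C)C)C(C)C | intermediate
4 | methyl 4-hydroxy-3,5-dimethoxybenzoate (methyl syringate) | COC(=O)c1cc(OC)c(O)c(OC)c1 | starting material
5 | methyl 3,5-dimethoxy-4-{[(2S)-1-methoxy-1-oxo-3-[(triisopropylsilyl)oxy]propan-2-yl]oxy}benzoate | COC(=O)[C@H](CO[Si](C(C)C)(C(C)C)C(C)C)Oc1c(OC)cc(C(=O)OC)cc1OC | intermediate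
6 | methyl 3,5-dimethoxy-4-{[(2S)-1-oxo-3-[(triisopropylsilyl)oxy]propan-2-yl]oxy}benzoate | O=C[C@H](CO[Si](C(C)C)(C(C)C)C(C)C)Oc1c(OC)cc(C(=O)OC)cc1OC | intermediate
7 | 4-bromo-2-methoxyphenol | COc1cc(Br)ccc1O | starting material
8 | (4-bromo-2-methoxyphenoxy)triisopropylsilane | COc1cc(Br)ccc1O[Si](C(C)C)(C(C)C)C(C)C | intermediate
9 | {3-methoxy-4-[(triisopropylsilyl)oxy]phenyl}magnesium bromide | COc1cc([Mg]Br)ccc1O[Si](C(C)C)(C(C)C)C(C)C | intermediate
10 | methyl 4-{[(1S,2S)-1-hydroxy-1-{3-methoxy-4-[(triisopropylsilyl)oxy]phenyl}-3-[(triisopropylsilyl)oxy]propan-2-yl]oxy}-3,5-dimethoxybenzoate | COc1cc([C@H](O)[C@H](CO[Si](C(C)C)(C(C)C)C(C)C)Oc2c(OC)cc(C(=O)OC)cc2OC)ccc1O[Si](C(C)C)(C(C)C)C(C)C | intermediate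
11 | methyl 4-{[(1S,2S)-1,3-dihydroxy-1-(4-hydroxy-3-methoxyphenyl)propan-2-yl]oxy}-3,5-dimethoxybenzoate | COc1cc([C@H](O)[C@H](CO)Oc2c(OC)cc(C(=O)OC)cc2OC)ccc1O | intermediate
12 | 4-{[(1S,2S)-1,3-dihydroxy-1-(4-hydroxy-3-methoxyphenyl)propan-2-yl]oxy}-3,5-dimethoxybenzoic acid | COc1cc([C@H](O)[C@H](CO)Oc2c(OC)cc(C(=O)O)cc2OC)ccc1O | target

## Step count and least certain steps

Total step count: 9. Longest linear sequence: 7 steps (steps 1, 2, 3, 4, 7, 8, 9 from 1); the ring A branch (steps 5 and 6) joins at step 7.

Step 7 (key step). The most likely failure is poor facial selectivity. Transfer of the aryl group from a reactive arylmagnesium species may outrun chelate formation, or the aryloxy oxygen may bind magnesium too weakly to override the dipolar Felkin–Anh preference. Partial epimerisation of C8 before the addition would in addition lower the enantiomeric purity.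

Fallback, setting out from 6 and 9 and returning at 10: the addition is run in THF without MgBr2·OEt2, where the Felkin–Anh pathway should prevail and give mainly the erythro epimer methyl 4-{[(1R,2S)-1-hydroxy-1-{3-methoxy-4-[(triisopropylsilyl)oxy]phenyl}-3-[(triisopropylsilyl)oxy]propan-2-yl]oxy}-3,5-dimethoxybenzoate F1 beside some 10. The mixture of epimers is oxidised with Dess–Martin periodinane (NaHCO3, CH2Cl2, 0 °C) to the single ketone methyl 3,5-dimethoxy-4-{[(2S)-1-{3-methoxy-4-[(triisopropylsilyl)oxy]phenyl}-1-oxo-3-[(triisopropylsilyl)oxy]propan-2-yl]oxy}benzoate F2. F2 is reduced with LiBH(s-Bu)3 in THF at −78 °C. In the ketone the same Felkin–Anh preference (hydride anti to the C8–O4′ bond, past the C8 hydrogen) should now lead to the threo alcohol, so the route is rejoined at 10.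

Step 3. The most likely failure is sluggish displacement with competing elimination or alkylation of the reduced azodicarboxylate, because the nucleophilic oxygen is flanked by two methoxy groups and the carbinol by a bulky silyloxymethyl group.

Fallback, setting out from 3 and returning at 5: the hydroxyl of 3 is converted with Tf2O and 2,6-lutidine in CH2Cl2 at −78 °C into the triflate methyl (2R)-3-[(triisopropylsilyl)oxy]-2-{[(trifluoromethyl)sulfonyl]oxy}propanoate F3. F3 is treated cold with 4 and K2CO3 in MeCN; direct SN2 displacement by the phenoxide, again with inversion, should give 5.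

Step 4. The most likely failures are over-reduction to the primary alcohol, competing attack on the ring B ester, and erosion of the C8 configuration during work-up, because two methyl esters compete and the product aldehyde is enolisable.

Fallback, setting out from 5 and returning at 6: NaBH4 in THF/MeOH at 0 °C should reduce only the activated aliphatic ester, to the primary alcohol methyl 4-{[(2R)-1-hydroxy-3-[(triisopropylsilyl)oxy]propan-2-yl]oxy}-3,5-dimethoxybenzoate F4. The spatial arrangement is unchanged; the descriptor changes only through the priority rules. Oxidation with Dess–Martin periodinane buffered with NaHCO3 in CH2Cl2 at 0 °C should then give 6. The reduction is kept cold and short so that the silyl group does not migrate between the two primary oxygens.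

Step 9. The most likely failure is base-induced degradation of the unprotected 4-hydroxybenzylic alcohol (phenolate-driven loss of the C7 hydroxyl, or air oxidation of the phenolate) during a hydrolysis that may be slow for an electron-rich benzoate.

Fallback, setting out from 7 and 6 and returning at 12: the ring A phenol is carried as a base-stable benzyl ether instead.
- Alkylation of 7 with BnBr and K2CO3 in DMF gives 1-(benzyloxy)-4-bromo-2-methoxybenzene F5.
- Magnesium insertion gives [4-(benzyloxy)-3-methoxyphenyl]magnesium bromide F6.
- Addition to 6 under the conditions of step 7 gives methyl 4-{[(1S,2S)-1-[4-(benzyloxy)-3-methoxyphenyl]-1-hydroxy-3-[(triisopropylsilyl)oxy]propan-2-yl]oxy}-3,5-dimethoxybenzoate F7.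
- Bu4NF then frees O9 to give methyl 4-{[(1S,2S)-1-[4-(benzyloxy)-3-methoxyphenyl]-1,3-dihydroxypropan-2-yl]oxy}-3,5-dimethoxybenzoate F8.
- LiOH hydrolyses the ester, while no phenolate can form, to give 4-{[(1S,2S)-1-[4-(benzyloxy)-3-methoxyphenyl]-1,3-dihydroxypropan-2-yl]oxy}-3,5-dimethoxybenzoic acid F9.
- Neutral hydrogenolysis of the benzyl ether (H2, Pd/C, EtOAc/EtOH, stopped as soon as F9 is consumed) gives 12.

This fallback costs one more step in the longest sequence.

## Further compounds

F1 | step 7 | methyl 4-{[(1R,2S)-1-hydroxy-1-{3-methoxy-4-[(triisopropylsilyl)oxy]phenyl}-3-[(triisopropylsilyl)oxy]propan-2-yl]oxy}-3,5-dimethoxybenzoate | COc1cc([C@@H](O)[C@H](CO[Si](C(C)C)(C(C)C)C(C)C)Oc2c(OC)cc(C(=O)OC)cc2OC)ccc1O[Si](C(C)C)(C(C)C)C(C)C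
F2 | step 7 | methyl 3,5-dimethoxy-4-{[(2S)-1-{3-methoxy-4-[(triisopropylsilyl)oxy]phenyl}-1-oxo-3-[(triisopropylsilyl)oxy]propan-2-yl]oxy}benzoate | COc1cc(C(=O)[C@H](CO[Si](C(C)C)(C(C)C)C(C)C)Oc2c(OC)cc(C(=O)OC)cc2OC)ccc1O[Si](C(C)C)(C(C)C)C(C)C
F3 | step 3 | methyl (2R)-3-[(triisopropylsilyl)oxy]-2-{[(trifluoromethyl)sulfonyl]oxy}propanoate | COC(=O)[C@H](OS(=O)(=O)C(F)(F)F)CO[Si](C(C)C)(C(C)C)C(C)C
F4 | step 4 | methyl 4-{[(2R)-1-hydroxy-3-[(triisopropylsilyl)oxy]propan-2-yl]oxy}-3,5-dimethoxybenzoate | OC[C@H](CO[Si](C(C)C)(C(C)C)C(C)C)Oc1c(OC)cc(C(=O)OC)cc1OC
F5 | step 9 | 1-(benzyloxy)-4-bromo-2-methoxybenzene | COc1cc(Br)ccc1OCc1ccccc1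
F6 | step 9 | [4-(benzyloxy)-3-methoxyphenyl]magnesium bromide | COc1cc([Mg]Br)ccc1OCc1ccccc1
F7 | step 9 | methyl 4-{[(1S,2S)-1-[4-(benzyloxy)-3-methoxyphenyl]-1-hydroxy-3-[(triisopropylsilyl)oxy]propan-2-yl]oxy}-3,5-dimethoxybenzoate | COc1cc([C@H](O)[C@H](CO[Si](C(C)C)(C(C)C)C(C)C)Oc2c(OC)cc(C(=O)OC)cc2OC)ccc1OCc1ccccc1
F8 | step 9 | methyl 4-{[(1S,2S)-1-[4-(benzyloxy)-3-methoxyphenyl]-1,3-dihydroxypropan-2-yl]oxy}-3,5-dimethoxybenzoate | COc1cc([C@H](O)[C@H](CO)Oc2c(OC)cc(C(=O)OC)cc2OC)ccc1OCc1ccccc1
F9 | step 9 | 4-{[(1S,2S)-1-[4-(benzyloxy)-3-methoxyphenyl]-1,3-dihydroxypropan-2-yl]oxy}-3,5-dimethoxybenzoic acid | COc1cc([C@H](O)[C@H](CO)Oc2c(OC)cc(C(=O)O)cc2OC)ccc1OCc1ccccc1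
A1 | alternative 1 | ethyl (2R,3S)-3-(4-acetoxy-3-methoxyphenyl)-2-[2,6-dimethoxy-4-(methoxycarbonyl)phenoxy]-3-hydroxypropanoate | COc1cc([C@H](O)[C@H](C(=O)OCC)Oc2c(OC)cc(C(=O)OC)cc2OC)ccc1OC(C)=O
A2 | alternative 1 | ethyl diazoacetate | CCOC(=O)C=[N+]=[N-]
A3 | alternative 1 | 4-formyl-2-methoxyphenyl acetate (vanillin acetate) | COc1cc(C=O)ccc1OC(C)=O
A4 | alternative 2 | methyl 4-{[(1S,2S)-1-[4-(benzyloxy)-3-methoxyphenyl]-1-hydroxybut-3-en-2-yl]oxy}-3,5-dimethoxybenzoate | COc1cc([C@H](O)[C@H](C=C)Oc2c(OC)cc(C(=O)OC)cc2OC)ccc1OCc1ccccc1
A5 | alternative 2 | (2S,3S)-2-[4-(benzyloxy)-3-methoxyphenyl]-3-ethenyloxirane | COc1cc([C@@H]2O[C@H]2C=C)ccc1OCc1ccccc1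
A6 | alternative 3 | ethyl (2R,3S)-3-[4-(benzyloxy)-3-methoxyphenyl]-2-[2,6-dimethoxy-4-(methoxycarbonyl)phenoxy]-3-hydroxypropanoate | COc1cc([C@H](O)[C@H](C(=O)OCC)Oc2c(OC)cc(C(=O)OC)cc2OC)ccc1OCc1ccccc1
A7 | alternative 3 | ethyl 3-[4-(benzyloxy)-3-methoxyphenyl]-2-[2,6-dimethoxy-4-(methoxycarbonyl)phenoxy]-3-oxopropanoate (racemic) | CCOC(=O)C(Oc1c(OC)cc(C(=O)OC)cc1OC)C(=O)c1ccc(OCc2ccccc2)c(OC)c1
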